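**Plan**
1. Numbering (guaiane): cyclopentenone C1(H)–C2H2–C3(=O)–C4(Me)=C5; seven-membered ring C1–C5–C6–C7–C8–C9–C10; C7 bears C11(Me)2OAc, C8 the methacrylate, C10 a methyl.
2. Retrosynthesis: remove the two esters, then cut C2–C3, C3–C4 and C1–C5. The enone carbonyl C3 between the C2 methylene and the methyl-bearing C4=C5 is the retron of an alkyne + alkene + CO [2+2+1], so both carbocycles open to an acyclic 1,8-enyne (but-2-ynyl on C7, vinyl on C10).
3. The O8/O11 1,3-diol is tied as a temporary 1,3-dioxane (acetonide) that holds the two chains cis for the seven-ring closure; it is removed after the key step.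
4. The chain is cut at C7–C8 (syn aldol of a hex-4-ynoyl imide with (R)-citronellal) and at the two C11–methyl bonds (Grignard); the vinyl group is the degraded prenyl tail of citronellal.
5. Forward: imide, aldol, ester, diol, dioxane, tail degradation, then one Pauson–Khand step that forms the seven-membered ring (C1–C5) and the cyclopentenone (C2–C3, C3–C4) together, then acetonide removal, methacrylate, acetate.
6. Stereochemistry: C10 from (R)-citronellal; C7 and C8 from the auxiliary-controlled syn aldol; C1 in the key step by 1,2-induction from C10.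

Key step: step 8

Remark: hex-4-ynoic acid, (S)-4-benzyloxazolidin-2-one and (R)-citronellal are taken as catalogue compounds; atom numbers in the text are the guaiane numbers of line 1.

Step 1
Reactants: 1 hex-4-ynoic acid; 2 (S)-4-benzyloxazolidin-2-one
Product: 4 (S)-4-benzyl-3-(hex-4-ynoyl)oxazolidin-2-one, via hex-4-ynoic pivalic anhydride 3 (not isolated)
Conditions: PivCl, Et3N, THF, −20 °C; then LiCl, 2, −20 °C → rt
Reagents that add atoms: none
Why: N-acylation of the oxazolidinone through the mixed pivalic anhydride, which is attacked at the less hindered hexynoyl carbonyl under LiCl activation; no stereocentre is formed.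

Step 2
Reactants: 4 (S)-4-benzyl-3-(hex-4-ynoyl)oxazolidin-2-one; 5 (R)-citronellal
Product: 8 (S)-4-benzyl-3-[(2S,3R,5R)-2-(but-2-yn-1-yl)-3-hydroxy-5,9-dimethyldec-8-enoyl]oxazolidin-2-one, via (Z)-dibutylboron enolate 6 (not isolated), via dibutylboron aldolate 7 (not isolated)
Conditions: Bu2BOTf, iPr2NEt, CH2Cl2, 0 °C; 5, −78 → 0 °C; then pH 7 buffer, MeOH, 30% H2O2, 0 °C
Reagents that add atoms: none
Why: Evans syn aldol: the Z boron enolate reacts through a closed Zimmerman–Traxler chair in which the benzyl group of the auxiliary blocks one enolate face, which should set C7 (S) and C8 (R) syn irrespective of the remote C10 methyl.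

Step 3
Reactants: 8 aldol adduct
Product: 9 methyl (2S,3R,5R)-2-(but-2-yn-1-yl)-3-hydroxy-5,9-dimethyldec-8-enoate
Conditions: Sm(OTf)3 (cat.), MeOH, rt
Reagents that add atoms: methanol, CO
Why: Lewis-acid-catalysed methanolysis of the chelated exocyclic imide carbonyl releases the auxiliary without base, so retro-aldol cleavage and C7 epimerisation should be avoided.

Step 4
Reactants: 9 methyl ester
Product: 11 (3S,4R,6R)-3-(but-2-yn-1-yl)-2,6,10-trimethylundec-9-ene-2,4-diol, via methyl ketone 10 (not isolated)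
Conditions: MeMgBr (5 equiv), THF, −40 → 0 °C; aq NH4Cl
Reagents that add atoms: methylmagnesium bromide, C[Mg]Br
Why: double Grignard addition to the ester, with the β-hydroxyl carried as its magnesium alkoxide, installs both C11 methyls and the tertiary alcohol without touching C7 or C8.

Step 5
Reactants: 11 diol
Product: 12 (5S,6R)-5-(but-2-yn-1-yl)-6-[(2R)-2,6-dimethylhept-5-en-1-yl]-2,2,4,4-tetramethyl-1,3-dioxane
Conditions: 2-methoxypropene, PPTS (cat.), CH2Cl2, 0 °C
Reagents that add atoms: 2-methoxypropene, COC(C)=C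
Why: acid-catalysed ketalisation closes the six-membered isopropylidene acetal of the 1,3-diol, the temporary ring that holds the butynyl and alkenyl chains cis on adjacent ring carbons.

Step 6
Reactants: 12 dioxane
Product: 15 (4R)-5-[(4R,5S)-5-(but-2-yn-1-yl)-2,2,6,6-tetramethyl-1,3-dioxan-4-yl]-4-methylpentanoic acid, via ozonide 13 (not isolated), via aldehyde 14 (not isolated)
Conditions: O3 (1 equiv), CH2Cl2, −78 °C; PPh3, −78 °C → rt; then NaClO2, NaH2PO4, 30% H2O2, MeCN/H2O, 0 °C
Reagents that add atoms: ozone, [O-][O+]=O; sodium chlorite, [Na+].[O-]Cl=O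
Why: the electron-rich trisubstituted alkene is ozonised far faster than the internal alkyne, and buffered Pinnick oxidation of the aldehyde (peroxide as hypochlorite scavenger) should give the acid without touching alkyne or acetal.

Step 7
Reactants: 15 acid
Product: 16 (5S,6R)-5-(but-2-yn-1-yl)-2,2,4,4-tetramethyl-6-[(2S)-2-methylbut-3-en-1-yl]-1,3-dioxane
Conditions: Pb(OAc)4, Cu(OAc)2 (cat.), pyridine, PhH, 80 °C
Reagents that add atoms: none
Why: Kochi oxidative decarboxylation: the tetravalent lead carboxylate fragments to the primary C2 radical, which divalent copper oxidises with loss of a C1 hydrogen to the terminal alkene; C10 is not affected.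

Step 8
Reactants: 16 enyne
Product: 18 (1R,7S,8R,10S)-8,11-(isopropylidenedioxy)guai-4-en-3-one (dioxane-fused hydroazulenone), via hexacarbonyldicobalt alkyne complex 17 (not isolated)
Conditions: Co2(CO)8 (1.1 equiv), CH2Cl2, rt; then 4 Å MS, Me3NO (6 equiv), 0 °C → rt
Reagents that add atoms: dicobalt octacarbonyl, O=C=[Co](=C=O)(=C=O)(=C=O)[Co](=C=O)(=C=O)(=C=O)=C=O
Why: Intramolecular Pauson–Khand [2+2+1]: the C4≡C5 alkyne is bound as its Co2(CO)6 complex 17, amine-oxide removal of one CO lets the C1=C2 alkene coordinate and insert into the Co–C5 bond (C1–C5), a carbonyl ligand then inserts into the Co–C2 bond to make the C2–C3 bond, and reductive elimination joins C3 to C4. The closest known reaction type is the cobalt-mediated Pauson–Khand cyclisation of 1,8-enynes whose tether is held by a ring, which gives bicyclo[5.3.0]decenones. The seven-membered ring closes by the C1–C5 bond in the exo mode with respect to both π-bonds (C2 and C4 stay outside it), and the cyclopentenone closes on that new bond by CO insertion and reductive elimination, so that C3 ends between the C2 methylene and the methyl-bearing C4. The only new stereocentre, C1, is controlled by C10: allylic 1,3-strain keeps H10 in the plane of the vinyl group and the tethered cobalt–alkyne can reach only the face on the C9 side, which should put H1 anti to H10 and C2 trans to the C10 methyl (1R). The step needs cyclisation to outrun loss of cobalt from the alkyne and needs a single regiochemistry; the cis-5,6-disubstituted dioxane holds the two chains gauche on one face, the alkene is monosubstituted and the alkyne internal, and the tethered alkyne carbon necessarily becomes the β-carbon C5. Because C1 is the γ-position of the enone, a minor C1 epimer could be drawn toward this trans isomer with base.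

Step 9
Reactants: 18 dioxane-fused hydroazulenone
Product: 19 (5S,6R,8S,8aR)-6-hydroxy-5-(2-hydroxypropan-2-yl)-3,8-dimethyl-4,5,6,7,8,8a-hexahydroazulen-2(1H)-one
Conditions: AcOH/H2O 4:1, 40 °C
Reagents that add atoms: none
Why: mild acid hydrolysis of the crowded tetramethyl-dioxane releases the 1,3-diol, while the enone and the tertiary carbinol should tolerate dilute acetic acid.

Step 10
Reactants: 19 diol
Product: 20 (5S,6R,8S,8aR)-5-(2-hydroxypropan-2-yl)-3,8-dimethyl-2-oxo-1,2,4,5,6,7,8,8a-octahydroazulen-6-yl 2-methylprop-2-enoate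
Conditions: methacryloyl chloride (1.2 equiv), Et3N, DMAP (cat.), BHT (trace), CH2Cl2, −20 → 0 °C
Reagents that add atoms: methacryloyl chloride, C=C(C)C(=O)Cl
Why: DMAP-catalysed acylation is much faster at the secondary C8 hydroxyl than at the tertiary C11 hydroxyl, so a slight excess of acid chloride should give the monoester.

Step 11
Reactants: 20 hydroxy methacrylate
Product: 21 (5S,6R,8S,8aR)-5-(2-acetoxypropan-2-yl)-3,8-dimethyl-2-oxo-1,2,4,5,6,7,8,8a-octahydroazulen-6-yl 2-methylprop-2-enoate (target)
Conditions: Ac2O, DMAP, Et3N, CH2Cl2, 40 °C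
Reagents that add atoms: acetic anhydride, CC(=O)OC(C)=O
Why: nucleophilic catalysis by DMAP (N-acetylpyridinium) acetylates the hindered tertiary alcohol without acid, so neither elimination at C11 nor cleavage of the methacrylate is expected.

**Compound list**
1 | hex-4-ynoic acid | CC#CCCC(=O)O | starting material
2 | (S)-4-benzyloxazolidin-2-one | O=C1OC[C@H](Cc2ccccc2)N1 | starting material
3 | hex-4-ynoic pivalic anhydride | CC#CCCC(=O)OC(=O)C(C)(C)C | intermediate
4 | (S)-4-benzyl-3-(hex-4-ynoyl)oxazolidin-2-one | CC#CCCC(=O)N1[C@@H](Cc2ccccc2)COC1=O | intermediate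
5 | (R)-citronellal, (3R)-3,7-dimethyloct-6-enal | O=CC[C@H](C)CCC=C(C)C | starting material
6 | (Z)-dibutylboron enolate of 4 | CC#CC/C=C(\OB(CCCC)CCCC)N1[C@@H](Cc2ccccc2)COC1=O | intermediate
7 | dibutylboron aldolate (O-boryl derivative of 8) | CC#CC[C@H](C(=O)N1[C@@H](Cc2ccccc2)COC1=O)[C@H](OB(CCCC)CCCC)C[C@H](C)CCC=C(C)C | intermediate
8 | (S)-4-benzyl-3-[(2S,3R,5R)-2-(but-2-yn-1-yl)-3-hydroxy-5,9-dimethyldec-8-enoyl]oxazolidin-2-one | CC#CC[C@H](C(=O)N1[C@@H](Cc2ccccc2)COC1=O)[C@H](O)C[C@H](C)CCC=C(C)C | intermediate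
9 | methyl (2S,3R,5R)-2-(but-2-yn-1-yl)-3-hydroxy-5,9-dimethyldec-8-enoate | CC#CC[C@H](C(=O)OC)[C@H](O)C[C@H](C)CCC=C(C)C | intermediate
10 | (3S,4R,6R)-3-(but-2-yn-1-yl)-4-hydroxy-6,10-dimethylundec-9-en-2-one | CC#CC[C@H](C(C)=O)[C@H](O)C[C@H](C)CCC=C(C)C | intermediate
11 | (3S,4R,6R)-3-(but-2-yn-1-yl)-2,6,10-trimethylundec-9-ene-2,4-diol | CC#CC[C@H](C(C)(C)O)[C@H](O)C[C@H](C)CCC=C(C)C | intermediate
12 | (5S,6R)-5-(but-2-yn-1-yl)-6-[(2R)-2,6-dimethylhept-5-en-1-yl]-2,2,4,4-tetramethyl-1,3-dioxane | CC#CC[C@H]1[C@@H](C[C@H](C)CCC=C(C)C)OC(C)(C)OC1(C)C | intermediate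
13 | ozonide (5,5-dimethyl-1,2,4-trioxolane) of the side-chain alkene of 12, epimers at the trioxolane CH | CC#CC[C@H]1[C@@H](C[C@H](C)CCC2OOC(C)(C)O2)OC(C)(C)OC1(C)C | intermediate
14 | (4R)-5-[(4R,5S)-5-(but-2-yn-1-yl)-2,2,6,6-tetramethyl-1,3-dioxan-4-yl]-4-methylpentanal | CC#CC[C@H]1[C@@H](C[C@H](C)CCC=O)OC(C)(C)OC1(C)C | intermediate
15 | (4R)-5-[(4R,5S)-5-(but-2-yn-1-yl)-2,2,6,6-tetramethyl-1,3-dioxan-4-yl]-4-methylpentanoic acid | CC#CC[C@H]1[C@@H](C[C@H](C)CCC(=O)O)OC(C)(C)OC1(C)C | intermediate
16 | (5S,6R)-5-(but-2-yn-1-yl)-2,2,4,4-tetramethyl-6-[(2S)-2-methylbut-3-en-1-yl]-1,3-dioxane | CC#CC[C@H]1[C@@H](C[C@H](C)C=C)OC(C)(C)OC1(C)C | intermediate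
17 | hexacarbonyldicobalt complex of the alkyne of 16 (C2Co2 tetrahedrane core) | CC12[Co]3(=C=O)(=C=O)(=C=O)[Co]1(=C=O)(=C=O)(=C=O)C23C[C@H]4[C@@H](C[C@H](C)C=C)OC(C)(C)OC4(C)C | intermediate
18 | (1R,7S,8R,10S)-8,11-(isopropylidenedioxy)guai-4-en-3-one | CC1(C)O[C@@H]2C[C@H](C)[C@H]3CC(=O)C(C)=C3C[C@@H]2C(C)(C)O1 | intermediate
19 | (5S,6R,8S,8aR)-6-hydroxy-5-(2-hydroxypropan-2-yl)-3,8-dimethyl-4,5,6,7,8,8a-hexahydroazulen-2(1H)-one | O[C@@H]1C[C@H](C)[C@H]2CC(=O)C(C)=C2C[C@@H]1C(C)(C)O | intermediate
20 | (5S,6R,8S,8aR)-5-(2-hydroxypropan-2-yl)-3,8-dimethyl-2-oxo-1,2,4,5,6,7,8,8a-octahydroazulen-6-yl 2-methylprop-2-enoate | C=C(C)C(=O)O[C@@H]1C[C@H](C)[C@H]2CC(=O)C(C)=C2C[C@@H]1C(C)(C)O | intermediate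
21 | (5S,6R,8S,8aR)-5-(2-acetoxypropan-2-yl)-3,8-dimethyl-2-oxo-1,2,4,5,6,7,8,8a-octahydroazulen-6-yl 2-methylprop-2-enoate | C=C(C)C(=O)O[C@@H]1C[C@H](C)[C@H]2CC(=O)C(C)=C2C[C@@H]1C(C)(C)OC(C)=O | target

**Total steps:** 11. **Longest linear sequence:** 11 (steps 1 to 11).

**Steps most likely to fail**

Step 8. The slow seven-membered alkene insertion may lose to decomplexation or reduction of the cobalt-bound alkyne, and facial control at C1 may be incomplete. The fallback sets out from aldehyde 14 (isolated at the PPh3 stage of step 6) and returns at 18, forming C1–C5 and C3–C4 instead and keeping the C2–C3 bond that citronellal already carries. Aldehyde 14 would be dehydrogenated (IBX, DMSO, 70 °C) to the (E)-enal F1. A zerovalent nickel catalyst (Ni(cod)2, PBu3, Et3B, MeOH/THF, 50 °C) should then join the enal β-carbon C1 to C5 and the aldehyde carbon C3 to C4 in a reductive [3+2] cycloaddition of enal and alkyne, giving the bicyclic cyclopentenol F2. Dess–Martin periodinane (CH2Cl2, rt) would oxidise the allylic alcohol to 18.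

Step 7. The primary radical may abstract the dioxane C–H by 1,5-hydrogen transfer or be trapped as an acetate instead of eliminating, and hot acetic acid may open the acetal. The fallback sets out from acid 15 and returns at 16 by halodecarboxylation followed by base elimination. PhI(OAc)2 and I2 under visible light (PhH, rt) should convert 15 into the primary iodide F3, since iodine-atom transfer is fast. E2 elimination with tBuOK (THF, 0 °C), which has β-hydrogens only at C1, would give the vinyl compound 16.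

Step 11. The crowded tertiary hydroxyl may fail to acylate or may dehydrate toward the isopropenyl/isopropylidene series, and long heating risks methacrylate polymerisation. The fallback sets out from diol 19 and returns at 21, delivering the acetyl group intramolecularly. MeC(OMe)3 with PPTS (CH2Cl2, rt) would give the cyclic orthoacetate F4. Brief aqueous AcOH should open it kinetically with the acyl group left on the more hindered oxygen, giving the hydroxy acetate F5 (tertiary acetate, free C8 hydroxyl). Methacrylic anhydride with DMAP (CH2Cl2, 0 °C, short time to outrun acetyl migration) would then give 21.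

**Further compounds**
F1 | step 8 | (2E,4S)-5-[(4R,5S)-5-(but-2-yn-1-yl)-2,2,6,6-tetramethyl-1,3-dioxan-4-yl]-4-methylpent-2-enal | CC#CC[C@H]1[C@@H](C[C@H](C)/C=C/C=O)OC(C)(C)OC1(C)C
F2 | step 8 | (1R,7S,8R,10S)-8,11-(isopropylidenedioxy)guai-4-en-3-ol, C3 epimers | CC1(C)O[C@@H]2C[C@H](C)[C@H]3CC(O)C(C)=C3C[C@@H]2C(C)(C)O1
F3 | step 7 | (5S,6R)-5-(but-2-yn-1-yl)-6-[(2S)-4-iodo-2-methylbutyl]-2,2,4,4-tetramethyl-1,3-dioxane | CC#CC[C@H]1[C@@H](C[C@H](C)CCI)OC(C)(C)OC1(C)C
F4 | step 11 | cyclic methyl orthoacetate of 19 (2-methoxy-2-methyl-1,3-dioxane across O8 and O11), epimers at the orthoester carbon | COC1(C)O[C@@H]2C[C@H](C)[C@H]3CC(=O)C(C)=C3C[C@@H]2C(C)(C)O1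
F5 | step 11 | 2-[(5S,6R,8S,8aR)-6-hydroxy-3,8-dimethyl-2-oxo-1,2,4,5,6,7,8,8a-octahydroazulen-5-yl]propan-2-yl acetate | O[C@@H]1C[C@H](C)[C@H]2CC(=O)C(C)=C2C[C@@H]1C(C)(C)OC(C)=O
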